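**Retrosynthetic overview**
1. Target 11 ⇒ 5'-O-prenyl ether 8 by a para-Claisen–Cope relay: the 5'-OH and the 2'-prenyl group both come from one aryl C–O bond.
2. 8 ⇒ 5'-bromoisoflavone 6 + prenyl alcohol 7 by C(aryl)–O coupling (key disconnection; the C–Br bond fixes the site).
3. 6 ⇒ deoxybenzoin 4 + a C1 unit from DMF, closing the pyranone ring at O1–C2; 4 ⇒ phloroglucinol 3 + bromo acid 2.
4. 2 ⇒ homovanillic acid 1 by ortho-bromination.
5. Ring order: rings A and B are bought intact; the pyranone ring C is the only ring formed (step 2).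

Assumption: the target has no stereocentre and no stereogenic double bond (the prenyl olefin carries two identical methyls), so it is achiral and no stereocontrol is needed.

**Step 1**
Reactants: 1 homovanillic acid, 2-(4-hydroxy-3-methoxyphenyl)acetic acid
Product: 2 2-(3-bromo-4-hydroxy-5-methoxyphenyl)acetic acid
Conditions: Br2 (1.02 equiv), AcOH, 15 °C → rt, 2 h
Reagents that add atoms: bromine, BrBr
Why: Electrophilic aromatic bromination; the free phenol directs to its only open ortho position (para is blocked), as in vanillin → 5-bromovanillin.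

**Step 2**
Reactants: 2 2-(3-bromo-4-hydroxy-5-methoxyphenyl)acetic acid; 3 phloroglucinol
Product: 6 3-(3-bromo-4-hydroxy-5-methoxyphenyl)-5,7-dihydroxy-4H-chromen-4-one, via deoxybenzoin 4 (not isolated), via enaminone 5 (not isolated)
Conditions: BF3·OEt2 (solvent), 85 °C, 1.5 h; then DMF, MsCl (3 equiv), 65 °C, 2 h; aq. NaOAc work-up
Reagents that add atoms: N,N-dimethylformamide, CN(C)C=O
Why: BF3-mediated Friedel–Crafts acylation gives the deoxybenzoin, the DMF/MsCl Vilsmeier-type reagent aminomethylenates its CH2, and the ortho-OH closes the pyranone by addition–elimination (O1–C2 bond, loss of Me2NH), i.e. the one-pot deoxybenzoin isoflavone synthesis; the aryl bromide and OMe are inert.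

**Step 3**
Reactants: 6 3-(3-bromo-4-hydroxy-5-methoxyphenyl)-5,7-dihydroxy-4H-chromen-4-one; 7 prenyl alcohol (3-methylbut-2-en-1-ol)
Product: 8 5,7-dihydroxy-3-[4-hydroxy-3-methoxy-5-(3-methylbut-2-enyloxy)phenyl]-4H-chromen-4-one
Conditions: CuI (10 mol%), 3,4,7,8-tetramethyl-1,10-phenanthroline (20 mol%), Cs2CO3 (4.5 equiv), 7 (20 equiv)/DMF, 90 °C, Ar, 24 h; pH 5 work-up
Reagents that add atoms: none
Why: Proposed new method: an Ullmann-type Cu(I)/phenanthroline C(aryl)–O coupling run on the unprotected triphenolic bromide, where the prenyl alkoxide (large excess) is the only competent O-nucleophile because the substrate aryloxides are chelated, vinylogous-acid-like or doubly ortho-flanked, and where no phenol can be O-prenylated because no allyl electrophile is present, so LCu(I)–OR oxidative addition to Ar–Br and C–O reductive elimination place the prenyloxy group only at C5'; the closest known reactions are the Cu-catalysed alkoxylation of 5-bromovanillin as its phenoxide and the CuI/phenanthroline etherification of aryl and vinyl halides with primary allylic alcohols, neither shown on a free polyphenolic isoflavone.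

**Step 4**
Reactants: 8 5,7-dihydroxy-3-[4-hydroxy-3-methoxy-5-(3-methylbut-2-enyloxy)phenyl]-4H-chromen-4-one
Product: 11 3-[4,5-dihydroxy-3-methoxy-2-(3-methylbut-2-enyl)phenyl]-5,7-dihydroxy-4H-chromen-4-one, via ortho-dienone 9 (not isolated), via para-dienone 10 (not isolated)
Conditions: Eu(fod)3 (20 mol%), NaHCO3, PhCl–THF 9:1, 85 °C, 24 h
Reagents that add atoms: none
Why: Aromatic para-Claisen–Cope rearrangement: [3,3] shift to C6' gives the ortho-dienone, which under aprotic Eu(III) catalysis undergoes a Cope [3,3] shift to C2' (para to O5') and then enolises, giving the normal prenyl group at C2' and the free 5'-OH; no stereocentre remains in the product.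

**Compound list**
1 | homovanillic acid, 2-(4-hydroxy-3-methoxyphenyl)acetic acid | COc1cc(CC(=O)O)ccc1O | starting material
2 | 2-(3-bromo-4-hydroxy-5-methoxyphenyl)acetic acid | COc1cc(CC(=O)O)cc(Br)c1O | intermediate
3 | phloroglucinol, benzene-1,3,5-triol | Oc1cc(O)cc(O)c1 | starting material
4 | deoxybenzoin, 2-(3-bromo-4-hydroxy-5-methoxyphenyl)-1-(2,4,6-trihydroxyphenyl)ethan-1-one (not isolated) | COc1cc(CC(=O)c2c(O)cc(O)cc2O)cc(Br)c1O | intermediate
5 | enaminone, 2-(3-bromo-4-hydroxy-5-methoxyphenyl)-3-(dimethylamino)-1-(2,4,6-trihydroxyphenyl)prop-2-en-1-one (not isolated; C=C geometry labile, not defined) | COc1cc(C(=CN(C)C)C(=O)c2c(O)cc(O)cc2O)cc(Br)c1O | intermediate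
6 | 3-(3-bromo-4-hydroxy-5-methoxyphenyl)-5,7-dihydroxy-4H-chromen-4-one | COc1cc(-c2coc3cc(O)cc(O)c3c2=O)cc(Br)c1O | intermediate
7 | prenyl alcohol, 3-methylbut-2-en-1-ol | CC(C)=CCO | starting material
8 | 5,7-dihydroxy-3-[4-hydroxy-3-methoxy-5-(3-methylbut-2-enyloxy)phenyl]-4H-chromen-4-one | COc1cc(-c2coc3cc(O)cc(O)c3c2=O)cc(OCC=C(C)C)c1O | intermediate
9 | ortho-dienone, 5,7-dihydroxy-3-[4-hydroxy-3-methoxy-6-(2-methylbut-3-en-2-yl)-5-oxocyclohexa-1,3-dien-1-yl]-4H-chromen-4-one (racemic, not isolated) | O=C1C(O)=C(OC)C=C(c2coc3cc(O)cc(O)c3c2=O)C1C(C)(C)C=C | intermediate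
10 | para-dienone, 5,7-dihydroxy-3-[4-hydroxy-5-methoxy-6-(3-methylbut-2-enyl)-3-oxocyclohexa-1,4-dien-1-yl]-4H-chromen-4-one (racemic, not isolated) | O=C1C=C(c2coc3cc(O)cc(O)c3c2=O)C(CC=C(C)C)C(OC)=C1O | intermediate
11 | 3-[4,5-dihydroxy-3-methoxy-2-(3-methylbut-2-enyl)phenyl]-5,7-dihydroxy-4H-chromen-4-one (achiral) | COc1c(O)c(O)cc(-c2coc3cc(O)cc(O)c3c2=O)c1CC=C(C)C | target

**Total step count:** 4. **Longest linear sequence:** 4 (1 → 2 → 6 → 8 → 11).

**Three steps most likely to fail**

Step 3 (the proposed new step). The polyphenoxide may sequester copper, or hydrodebromination or aryl ether by-products may win. The fallback uses known chemistry, sets out from 6 and comes back at 11. Compound 6 is treated with MOMCl/i-Pr2NEt (CH2Cl2–DMF, 0 °C → rt) to give 3-[3-bromo-5-methoxy-4-(methoxymethoxy)phenyl]-5-hydroxy-7-(methoxymethoxy)-4H-chromen-4-one F1; the chelated 5-OH stays free. F1 is coupled with 7 under the established Ullmann etherification conditions for protected aryl bromides (CuI, tetramethylphenanthroline, Cs2CO3, toluene, 110 °C) to give 5-hydroxy-3-[3-methoxy-4-(methoxymethoxy)-5-(3-methylbut-2-enyloxy)phenyl]-7-(methoxymethoxy)-4H-chromen-4-one F2. F2 is rearranged with Eu(fod)3 (CHCl3, 60 °C) to 5-hydroxy-3-[5-hydroxy-3-methoxy-4-(methoxymethoxy)-2-(3-methylbut-2-enyl)phenyl]-7-(methoxymethoxy)-4H-chromen-4-one F3. Finally 3 M HCl/MeOH at 40 °C removes both MOM groups and gives 11; the C-prenyl group has no ortho-OH to cyclise onto.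

Step 4. The free 5-OH/4-C=O and catechol-type sites may bind Eu, and enolisation of 9 may compete with the Cope step, giving the 6'-(1,1-dimethylallyl) isomer. The fallback switches to the peracylated substrate class for which this rearrangement is established; it sets out from 8 and comes back at 11. Compound 8 is acetylated (Ac2O, pyridine, DMAP, rt) to 5,7-diacetoxy-3-[4-acetoxy-3-methoxy-5-(3-methylbut-2-enyloxy)phenyl]-4H-chromen-4-one F4. The acetates remove the chelating sites and deactivate ring A against prenyl transfer. F4 is rearranged with Eu(fod)3 (CHCl3, 60 °C) to 5,7-diacetoxy-3-[4-acetoxy-5-hydroxy-3-methoxy-2-(3-methylbut-2-enyl)phenyl]-4H-chromen-4-one F5, and K2CO3/MeOH at 0 °C → rt then cleaves the three acetates to give 11.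

Step 2. The one-pot acylation/annulation may give mixtures with the bromoguaiacyl acid (incomplete acylation, O-formylation or O-mesylation). The fallback splits it into two stages with a different C1 donor and no acid in the ring closure; it sets out from 2 and 3 and comes back at 6. The BF3·OEt2 acylation is run alone and the deoxybenzoin 4 is isolated by aqueous NaOAc precipitation. Compound 4 is then treated with N,N-dimethylformamide dimethyl acetal (THF, 60 °C) to give the enaminone 5, which cyclises to 6 on AcOH work-up. No new compound is made (F0).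

**Further compounds**
F1 | step 3 | 3-[3-bromo-5-methoxy-4-(methoxymethoxy)phenyl]-5-hydroxy-7-(methoxymethoxy)-4H-chromen-4-one | COCOc1cc(O)c2c(=O)c(-c3cc(OC)c(OCOC)c(Br)c3)coc2c1
F2 | step 3 | 5-hydroxy-3-[3-methoxy-4-(methoxymethoxy)-5-(3-methylbut-2-enyloxy)phenyl]-7-(methoxymethoxy)-4H-chromen-4-one | COCOc1cc(O)c2c(=O)c(-c3cc(OC)c(OCOC)c(OCC=C(C)C)c3)coc2c1
F3 | step 3 | 5-hydroxy-3-[5-hydroxy-3-methoxy-4-(methoxymethoxy)-2-(3-methylbut-2-enyl)phenyl]-7-(methoxymethoxy)-4H-chromen-4-one | COCOc1cc(O)c2c(=O)c(-c3cc(O)c(OCOC)c(OC)c3CC=C(C)C)coc2c1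
F4 | step 4 | 5,7-diacetoxy-3-[4-acetoxy-3-methoxy-5-(3-methylbut-2-enyloxy)phenyl]-4H-chromen-4-one | CC(=O)Oc1cc(OC(C)=O)c2c(=O)c(-c3cc(OC)c(OC(C)=O)c(OCC=C(C)C)c3)coc2c1
F5 | step 4 | 5,7-diacetoxy-3-[4-acetoxy-5-hydroxy-3-methoxy-2-(3-methylbut-2-enyl)phenyl]-4H-chromen-4-one | CC(=O)Oc1cc(OC(C)=O)c2c(=O)c(-c3cc(O)c(OC(C)=O)c(OC)c3CC=C(C)C)coc2c1
F0 | step 2 | none | none
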